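Assumption: the SMILES is read as (5S)-4-hydroxy-5-(hydroxymethyl)-3-(13-methyltetradecanoyl)furan-2(5H)-one, i.e. the L-glycerate series at C5.

**Retrosynthetic overview**
- Target 12 is opened at the lactone C–O bond (O1–C2): the 2-hydroxyl of a glyceryl unit attacks the thioester of a 2-glyceryl-3-oxoacyl thioester (10, via diol 11) and the thiol leaves, as in off-loading from the carrier protein.
- 10 is cut at C3–C4: the C2 carbanion of the 3-oxoacyl thioester 6 attacks an activated L-glycerate (acid chloride 9, from 7 via salt 8).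
- 6 comes from a thioester Claisen extension of 13-methyltetradecanoic acid 3 with thioacetate 4.
- 3 comes from 11-bromoundecanoic acid 1 and isobutylmagnesium bromide 2.
- The only ring (the tetronate) is formed last, in step 5; the stereocentre comes unchanged from 7.

**Route**

Step 1
Reactants: 1 11-bromoundecanoic acid; 2 isobutylmagnesium bromide
Product: 3 13-methyltetradecanoic acid
Conditions: 2 (2.5 equiv), Li2CuCl4 (3 mol %), THF, −20 °C → rt; 1 M HCl work-up
Reagents that add atoms: none
Why: Kochi-type copper-catalysed sp3–sp3 cross-coupling of a primary bromide with a primary Grignard reagent, in which the first equivalent of 2 turns the acid into its inert bromomagnesium carboxylate so no protection is needed; no stereocentre.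

Step 2
Reactants: 3 13-methyltetradecanoic acid; 4 S-tert-butyl thioacetate
Product: 6 S-tert-butyl 15-methyl-3-oxohexadecanethioate, via acyl imidazolide 5 (not isolated)
Conditions: CDI (1.1 equiv), THF, rt, 1 h; then cannulated into 4 (3.3 equiv)/LiN(SiMe3)2 (3.3 equiv), THF, −78 → −40 °C; aq. NH4Cl
Reagents that add atoms: none
Why: Crossed Claisen condensation of a thioester lithium enolate with an acyl imidazolide, in which the product is held as its enolate and cannot add a second time, giving the 3-oxoacyl thioester that a ketosynthase would make; no stereocentre.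

Step 3
Reactants: 7 methyl (4S)-2,2-dimethyl-1,3-dioxolane-4-carboxylate
Product: 8 potassium (4S)-2,2-dimethyl-1,3-dioxolane-4-carboxylate
Conditions: KOH (1.0 equiv), MeOH, 0 °C → rt, 2 h; evaporate, triturate (Et2O), dry in vacuo
Reagents that add atoms: potassium hydroxide, [K+].[OH-]
Why: Saponification under mild conditions that leave the base-stable acetonide intact, and the carboxylate formed resists enolisation so the (S) centre is kept.

Step 4
Reactants: 8 potassium (4S)-2,2-dimethyl-1,3-dioxolane-4-carboxylate; 6 S-tert-butyl 15-methyl-3-oxohexadecanethioate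
Product: 10 S-tert-butyl 2-[(4S)-2,2-dimethyl-1,3-dioxolane-4-carbonyl]-15-methyl-3-oxohexadecanethioate (enolised tricarbonyl), via acid chloride 9 (not isolated)
Conditions: 8 (1.3 equiv), (COCl)2 (1.3 equiv), Et2O, 0 °C → rt; filtered solution added to 6, MgCl2 (1.2 equiv), pyridine (2.5 equiv), CH2Cl2, 0 °C → rt; cold aq. citric acid
Reagents that add atoms: none
Why: Rathke-type MgCl2/pyridine soft-enolisation C-acylation, in which the magnesium chelate of 6 attacks the glyceryl chloride at carbon (the chloride is made HCl-free from the salt so the acetonide survives), mirroring attack of the 3-oxoacyl thioester C2 carbanion on the glyceryl thioester; the (S) centre is carried through because pyridine at 0 °C is too weak to form the alkoxyketene.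

Step 5
Reactants: 10 S-tert-butyl 2-[(4S)-2,2-dimethyl-1,3-dioxolane-4-carbonyl]-15-methyl-3-oxohexadecanethioate
Product: 12 (5S)-4-hydroxy-5-(hydroxymethyl)-3-(13-methyltetradecanoyl)furan-2(5H)-one, via diol thioester 11 (not isolated)
Conditions: TFA–H2O (9:1), 0 °C, 20 min; evaporate cold (toluene chase); then AgO2CCF3 (1.5 equiv), THF, rt, dark; filter (Celite), 0.5 M HCl wash
Reagents that add atoms: none
Why: Proposed new method: aqueous acid hydrolyses the isopropylidene acetal to diol 11, then thiophilic monovalent silver binds the sulfur of the S-tert-butyl thioester (or expels AgSC(CH3)3 from the enol to give a diacylketene) and the 2-hydroxyl closes 5-exo-trig onto that acyl carbon to give the conjugated tetronate, the thermodynamic sink that a δ-lactone from the primary hydroxyl can also reach by O→O acyl shift, with C5 retained because none of its bonds is broken; the closest known reactions are the AgO2CCF3-promoted acylation of alcohols by S-tert-butyl 3-oxo thioesters and the lactonisation of 4-hydroxy-2-acyl-3-oxo esters to 3-acyltetronic acids.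

**Compound list**
1 | 11-bromoundecanoic acid | OC(=O)CCCCCCCCCCBr | starting material
2 | isobutylmagnesium bromide | CC(C)C[Mg]Br | starting material
3 | 13-methyltetradecanoic acid | CC(C)CCCCCCCCCCCC(=O)O | intermediate
4 | S-tert-butyl thioacetate | CC(=O)SC(C)(C)C | starting material
5 | 1-(13-methyltetradecanoyl)imidazole | CC(C)CCCCCCCCCCCC(=O)n1ccnc1 | intermediate
6 | S-tert-butyl 15-methyl-3-oxohexadecanethioate | CC(C)CCCCCCCCCCCC(=O)CC(=O)SC(C)(C)C | intermediate
7 | methyl (4S)-2,2-dimethyl-1,3-dioxolane-4-carboxylate | COC(=O)[C@@H]1COC(C)(C)O1 | starting material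
8 | potassium (4S)-2,2-dimethyl-1,3-dioxolane-4-carboxylate | [K+].[O-]C(=O)[C@@H]1COC(C)(C)O1 | intermediate
9 | (4S)-2,2-dimethyl-1,3-dioxolane-4-carbonyl chloride | ClC(=O)[C@@H]1COC(C)(C)O1 | intermediate
10 | S-tert-butyl 2-[(4S)-2,2-dimethyl-1,3-dioxolane-4-carbonyl]-15-methyl-3-oxohexadecanethioate | CC(C)CCCCCCCCCCCC(=O)C(C(=O)SC(C)(C)C)C(=O)[C@@H]1COC(C)(C)O1 | intermediate
11 | S-tert-butyl 2-[(2S)-2,3-dihydroxypropanoyl]-15-methyl-3-oxohexadecanethioate | CC(C)CCCCCCCCCCCC(=O)C(C(=O)SC(C)(C)C)C(=O)[C@@H](O)CO | intermediate
12 | (5S)-4-hydroxy-5-(hydroxymethyl)-3-(13-methyltetradecanoyl)furan-2(5H)-one | CC(C)CCCCCCCCCCCC(=O)C1=C(O)[C@H](CO)OC1=O | target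

**Totals**
Total step count: 5. Longest linear sequence: 4 steps (1 → 3 → 6 → 10 → 12; steps 1, 2, 4 and 5).

**Steps most likely to fail**

Step 5 is the riskiest. The primary hydroxyl may close to a δ-lactone, acid may cyclodehydrate the hydroxy-diketone to a 3(2H)-furanone, and C5 may epimerise. The fallback sets out from 7 and 6 and returns at 12. It tells the two hydroxyls apart before ring closure and reverses the bond order, O-acylation first and Dieckmann C–C closure second. Compound 7 is hydrolysed (Amberlyst-15, MeOH–H2O, 50 °C) to methyl (2S)-2,3-dihydroxypropanoate F1. The primary hydroxyl is tritylated (trityl chloride, pyridine, CH2Cl2) to give methyl (2S)-2-hydroxy-3-(trityloxy)propanoate F2. Thioester 6 is transacylated onto the secondary hydroxyl (AgO2CCF3, THF, rt) to give methyl (2S)-2-[(15-methyl-3-oxohexadecanoyl)oxy]-3-(trityloxy)propanoate F3. Lacey–Dieckmann cyclisation (Bu4NF, THF, rt) gives (5S)-4-hydroxy-3-(13-methyltetradecanoyl)-5-[(trityloxy)methyl]furan-2(5H)-one F4. TFA–H2O in CH2Cl2 then removes the trityl group to give 12.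

Step 4 is second. O-acylation may compete with C-acylation, the α-alkoxy acid chloride 9 may racemise through its ketene, and 10 may deacylate on work-up. The fallback sets out from 7 (with 4 and 3) and returns at 10. It swaps the order of the two C-acylations so that the only acid chloride used has no stereocentre. Crossed Claisen condensation of 7 with the lithium enolate of 4 (LiN(SiMe3)2, THF, −78 °C) gives S-tert-butyl 3-[(4S)-2,2-dimethyl-1,3-dioxolan-4-yl]-3-oxopropanethioate F5. Acid 3 is converted with (COCl)2 and catalytic DMF into 13-methyltetradecanoyl chloride F6. MgCl2/pyridine C-acylation of F5 with F6 in CH2Cl2 at 0 °C gives 10.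

Step 2 is third. The thioacetate enolate may self-condense or lose thiolate, and acylation may be incomplete. The fallback sets out from 3 and returns at 6, using an acylketene in place of the enolate Claisen. Acid 3 is coupled with Meldrum's acid (DCC, DMAP, CH2Cl2, 0 °C → rt) to give 5-(1-hydroxy-13-methyltetradecylidene)-2,2-dimethyl-1,3-dioxane-4,6-dione F7. Heating F7 with 2-methylpropane-2-thiol in toluene at 110 °C expels acetone and CO2, and the thiol traps the acylketene as 6.

**Further compounds**
F1 | step 5 | methyl (2S)-2,3-dihydroxypropanoate | COC(=O)[C@@H](O)CO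
F2 | step 5 | methyl (2S)-2-hydroxy-3-(trityloxy)propanoate | COC(=O)[C@@H](O)COC(c1ccccc1)(c1ccccc1)c1ccccc1
F3 | step 5 | methyl (2S)-2-[(15-methyl-3-oxohexadecanoyl)oxy]-3-(trityloxy)propanoate | CC(C)CCCCCCCCCCCC(=O)CC(=O)O[C@@H](COC(c1ccccc1)(c1ccccc1)c1ccccc1)C(=O)OC
F4 | step 5 | (5S)-4-hydroxy-3-(13-methyltetradecanoyl)-5-[(trityloxy)methyl]furan-2(5H)-one | CC(C)CCCCCCCCCCCC(=O)C1=C(O)[C@H](COC(c2ccccc2)(c2ccccc2)c2ccccc2)OC1=O
F5 | step 4 | S-tert-butyl 3-[(4S)-2,2-dimethyl-1,3-dioxolan-4-yl]-3-oxopropanethioate | CC(C)(C)SC(=O)CC(=O)[C@@H]1COC(C)(C)O1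
F6 | step 4 | 13-methyltetradecanoyl chloride | CC(C)CCCCCCCCCCCC(=O)Cl
F7 | step 2 | 5-(1-hydroxy-13-methyltetradecylidene)-2,2-dimethyl-1,3-dioxane-4,6-dione | CC(C)CCCCCCCCCCCC(O)=C1C(=O)OC(C)(C)OC1=O
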